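The numbers were set for the occasion; no experiment stands behind them.

In a one-step world of electrophile and nucleophile, a larger charge of nucleophile simply speeds the coupling, so I asked what these flasks would need for that picture to fail.

| flask | electrophile | nucleophile | gas | time |
|---|---|---|---|---|
| south-east | 0.30 M (fed, over 80 min) | 0.360 M | 72 mM (held) | 1.5 h |
| east | 0.30 M (fed, over 80 min) | 0.540 M | 72 mM (held) | 1.5 h |

    electrophile + nucleophile → acid set free + target (k1 = 6.70 /M/h)
    nucleophile + acid set free ⇌ protonated nucleophile, settled at all times (K2 = 9900 /M)
    acid set free + free base ⇌ salt of the base, settled at all times (K3 = 2.5 × 10⁵ /M)
    gas ⇌ free base, rate k4*(csat - [free base]) (k4 = 105 /h, csat = 72 mM)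
    2 electrophile → self-condensation product (k5 = 8.89 × 10⁻⁴ /M/h)
    nucleophile + target ⇌ idle adduct, settled at all times (K6 = 1.5 /M)

- percent here means electrophile units held: one self-condensation product counts as two
- what is said of target includes idle adduct
- two of one species on the left: rate k times its square, two consumed each time
- at the start none of free base is dissolved
- run time (south-east): 1.5 h

* part of the electrophile that has reacted at the end, south-east
* part of the electrophile that has reacted at the end, east
* what raising the concentration of nucleophile from its lowest to its highest value here does to the part of the electrophile that has reacted (changes below 5 percentage points count as none) (no change / it rises / it falls)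

Each coupling frees one acid, and nucleophile that takes up acid stops coupling, so the way of failing that I looked at was acid outrunning the free base, which has to enter from the gas. The gas delivers at most 7.56 M/h, when none is dissolved, while over the feed the acid can on average arrive no faster than the electrophile, at 0.225 M/h. Dividing the one by the other removes time and gives what I called the uptake headroom, the greatest delivery of free base per unit of acid fed, 33.6. That failure asked for a headroom below one, and both flasks, with the same feed, stood far above that.

With free base taken at saturation and nucleophile at its charge, acid in south-east would split 0.198 parts protonated nucleophile to one part salt, so as an approximation I neglected protonation and kept the idle adduct. I treated the coupling as pseudo-first-order, using the nucleophile at the point where half the charge of electrophile had become target, part of it held as adduct. That gave rate constants of 1.15 /h for south-east and 2.13 /h for east. A steady feed against this loss, then plain decay to the end, gave me 57.7% reacted in south-east and 76.8% in east, so that with more nucleophile it rises.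

The forecast gave 62% (57% to 67%) for south-east and 75% (70% to 80%) for east, and said it rises, holding that the “dissolved base is replenished quickly and stays near saturation”. Its south-east figure lay above mine and its east figure below mine.

The simulation gave 61.5% in south-east and 75.1% in east, so it rises by 14 percentage points, and with the headroom at 33.6 the free base of east read 0.0704 M after 1.33 h against 72 mM at saturation. In the neighbouring flask, like east but with 1.2 M of electrophile, the headroom fell to 8.40, still above one, and free base read 0.0707 M after 1.50 h, while unbound nucleophile, the limiting reagent at 0.450 equiv, was down to 4.5% of its charge with 41.1% of the electrophile reacted.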